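**Retrosynthetic overview**
- Target 11 ⇒ C6–O aryl bond, made last, from the 6-iodo-7-O-sulfate 7 by a copper-catalysed, borate-mediated hydroxylation (key step).
- 7 ⇒ O7–S bond: sulfuryl transfer to the most acidic hydroxyl (7-OH) of 6-iodokaempferol 3.
- 3 ⇒ C6–I bond: site-selective iodination of kaempferol 1 at the carbon between the 5-OH and 7-OH.
- No ring is built: rings A, C and B are bought intact in kaempferol, so no order of ring formation arises.

Assumption: the target has no stereocentre or axis (planar, achiral flavonol), so it is one achiral compound and needs no stereocontrol. It is delivered in the drawn hydrogen sulfate form by a cold acidic work-up; the potassium salt is the storage form.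

**Step 1**
Reactants: 1 kaempferol; 2 benzyltrimethylammonium dichloroiodate
Product: 3 6-iodokaempferol
Conditions: BnNMe3·ICl2 (1.0 equiv), CaCO3 (1.0 equiv), MeOH/CH2Cl2 (1:1), 0 °C to rt, dark, 4 h
Reagents that add atoms: benzyltrimethylammonium dichloroiodate, C[N+](C)(C)Cc1ccccc1.Cl[I-]Cl
Why: Electrophilic aromatic iodination attacks ring A, the phloroglucinol-type and most nucleophilic ring, and with a free 5-OH the carbon flanked by the 5-OH and the 7-oxygen (C6) is the expected site for an ICl2− salt under weakly basic conditions, while one equivalent at 0 °C limits 6,8-diiodination.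

**Step 2**
Reactants: 3 6-iodokaempferol; 4 potassium tert-butoxide; 5 sulfur trioxide–trimethylamine complex
Product: 7 potassium 6-iodokaempferol 7-O-sulfate, via potassium 7-phenoxide 6 (not isolated)
Conditions: KOtBu (1.0 equiv), DMF, 0 °C, 15 min, Ar; then Me3N·SO3 (1.15 equiv), rt, 16 h; C18 chromatography (H2O/MeOH)
Reagents that add atoms: potassium tert-butoxide, CC(C)(C)[O-].[K+]; sulfur trioxide–trimethylamine complex, C[N+](C)(C)S(=O)(=O)[O-]
Why: O-Sulfation by sulfuryl transfer from an SO3–amine complex to a phenoxide: one equivalent of base ionises only the 7-OH (a vinylogous acid conjugated to the C4 carbonyl, further acidified by the ortho iodine), while the chelated 3-OH and 5-OH and the less acidic 4'-OH stay protonated.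

**Step 3**
Reactants: 7 potassium 6-iodokaempferol 7-O-sulfate; 8 boric acid; 9 potassium hydroxide
Product: 11 6-hydroxykaempferol 7-O-(hydrogen sulfate) (target), via cyclic 5,6-borate 10 (not isolated)
Conditions: CuI (10 mol %), N,N'-bis(4-hydroxy-2,6-dimethylphenyl)oxalamide (10 mol %), B(OH)3 (3 equiv), KOH (5 equiv), sodium ascorbate (10 mol %), degassed DMSO/H2O (1:1), 60 °C, Ar, 12 h; then 1 M HCl to pH 2, 0 °C, immediate C18 desalting, lyophilise
Reagents that add atoms: boric acid, OB(O)O; potassium hydroxide, [K+].[OH-]
Why: Proposed new method: an Ullmann-type copper-catalysed hydroxylation in which tetrahydroxyborate made in the flask is the oxygen donor: the monovalent copper–oxalamide complex takes up a borate or hydroxide ligand, adds the C6–I bond (the most reactive halide, on a ring made less electron-rich by the 7-O-sulfate), and C–O reductive elimination from trivalent copper gives an aryl borate that the neighbouring 5-OH closes to the five-membered catechol borate 10, which shields the new 5,6-catechol from copper chelation and oxidation at about pH 10 until cold acid releases it, the aryl sulfate monoester anion being inert to base; the closest known reaction types are copper/oxalamide-catalysed hydroxylation of aryl halides, copper-mediated methoxylation of 6-halo-5,7-dihydroxyflavones and palladium-catalysed hydroxylation with boric acid, none shown on an unprotected polyphenolic aryl iodide carrying an O-sulfate.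

**Compound list**
1 | kaempferol (3,5,7-trihydroxy-2-(4-hydroxyphenyl)chromen-4-one) | O=c1c(O)c(-c2ccc(O)cc2)oc2cc(O)cc(O)c12 | starting material
2 | benzyltrimethylammonium dichloroiodate | C[N+](C)(C)Cc1ccccc1.Cl[I-]Cl | starting material
3 | 6-iodokaempferol (3,5,7-trihydroxy-2-(4-hydroxyphenyl)-6-iodochromen-4-one) | O=c1c(O)c(-c2ccc(O)cc2)oc2cc(O)c(I)c(O)c12 | intermediate
4 | potassium tert-butoxide | CC(C)(C)[O-].[K+] | starting material
5 | sulfur trioxide–trimethylamine complex | C[N+](C)(C)S(=O)(=O)[O-] | starting material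
6 | potassium 7-phenoxide of 6-iodokaempferol | O=c1c(O)c(-c2ccc(O)cc2)oc2cc([O-])c(I)c(O)c12.[K+] | intermediate
7 | potassium 6-iodokaempferol 7-O-sulfate (potassium 3,5-dihydroxy-2-(4-hydroxyphenyl)-6-iodo-4-oxochromen-7-yl sulfate) | O=c1c(O)c(-c2ccc(O)cc2)oc2cc(OS(=O)(=O)[O-])c(I)c(O)c12.[K+] | intermediate
8 | boric acid | OB(O)O | starting material
9 | potassium hydroxide | [K+].[OH-] | starting material
10 | dipotassium cyclic 5,6-O,O-dihydroxyborate of 6-hydroxykaempferol 7-O-sulfate (five-membered ring C5–O–B(OH)2–O–C6, tetracoordinate boron) | O=c1c(O)c(-c2ccc(O)cc2)oc2cc(OS(=O)(=O)[O-])c3O[B-](O)(O)Oc3c12.[K+].[K+] | intermediate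
11 | 6-hydroxykaempferol 7-O-(hydrogen sulfate) (3,5,6-trihydroxy-2-(4-hydroxyphenyl)-4-oxochromen-7-yl hydrogen sulfate) | O=c1c(O)c(-c2ccc(O)cc2)oc2cc(OS(=O)(=O)O)c(O)c(O)c12 | target

**Step count and risks**
Total step count: 3. Longest linear sequence: 3 steps (1 → 3 → 7 → 11).

Step 3 (the proposed new C–O coupling) is the most likely to fail. The expected failure modes are hydrodeiodination to kaempferol 7-sulfate, sequestration of copper by the 3-hydroxy-4-keto site, sulfate migration to the new 6-oxygen, and oxidation of the product. The fallback uses only known chemistry and moves the oxygen in before the sulfate. It sets out from 3: Ullmann-type methoxylation of unprotected 3 (NaOMe, CuBr, DMF/MeOH, 110 °C, Ar) gives 6-methoxykaempferol F6. BBr3 (CH2Cl2, −78 °C to rt) cleaves the aryl methyl ether to 6-hydroxykaempferol F7. KOtBu (1.0 equiv) and Me3N·SO3 in DMF then sulfate the most acidic 7-OH to give the potassium salt of the target F8. Cold 1 M HCl and C18 desalting convert this into 11, where the fallback rejoins the route.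

Step 1 is the second risk. Iodination of free kaempferol may give C8 or 6,8-bis-iodination, so the site must be checked by HMBC from the chelated 5-OH proton. The fallback puts the substrate into the 5-hydroxy-7-alkoxy pattern for which C6 iodination is best established. It sets out from 1: BnBr (3.3 equiv), K2CO3, DMF, rt gives 3,7,4'-tri-O-benzylkaempferol F1, with the chelated 5-OH left free. BnNMe3·ICl2 and CaCO3 in MeOH/CH2Cl2 give 3,7,4'-tri-O-benzyl-6-iodokaempferol F2. BCl3 with pentamethylbenzene (CH2Cl2, −78 °C) removes the benzyl ethers without touching the C–I bond and returns to 3.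

Step 2 is the third risk. Sulfation controlled by acidity may give mixtures with 4'- or 3-sulfates or over-sulfation. The fallback replaces acidity control by protecting-group control. It sets out from 3: Ac2O/pyridine gives 6-iodokaempferol 3,5,7,4'-tetraacetate F3. PhSH and imidazole in NMP at 0 °C remove only the most labile 7-O-acetyl to give 3,5,4'-tri-O-acetyl-6-iodokaempferol F4. SO3·pyridine in pyridine sulfates the single free hydroxyl to give pyridinium 3,5,4'-tri-O-acetyl-6-iodokaempferol 7-O-sulfate F5. K2CO3 in MeOH removes the three acetates and exchanges the cation, returning to 7.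

**Further compounds**
F1 | step 1 | 3,7,4'-tri-O-benzylkaempferol | O=c1c(OCc2ccccc2)c(-c2ccc(OCc3ccccc3)cc2)oc2cc(OCc3ccccc3)cc(O)c12
F2 | step 1 | 3,7,4'-tri-O-benzyl-6-iodokaempferol | O=c1c(OCc2ccccc2)c(-c2ccc(OCc3ccccc3)cc2)oc2cc(OCc3ccccc3)c(I)c(O)c12
F3 | step 2 | 6-iodokaempferol 3,5,7,4'-tetraacetate | CC(=O)Oc1ccc(-c2oc3cc(OC(C)=O)c(I)c(OC(C)=O)c3c(=O)c2OC(C)=O)cc1
F4 | step 2 | 3,5,4'-tri-O-acetyl-6-iodokaempferol | CC(=O)Oc1ccc(-c2oc3cc(O)c(I)c(OC(C)=O)c3c(=O)c2OC(C)=O)cc1
F5 | step 2 | pyridinium 3,5,4'-tri-O-acetyl-6-iodokaempferol 7-O-sulfate | CC(=O)Oc1ccc(-c2oc3cc(OS(=O)(=O)[O-])c(I)c(OC(C)=O)c3c(=O)c2OC(C)=O)cc1.c1cc[nH+]cc1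
F6 | step 3 | 6-methoxykaempferol | O=c1c(O)c(-c2ccc(O)cc2)oc2cc(O)c(OC)c(O)c12
F7 | step 3 | 6-hydroxykaempferol | O=c1c(O)c(-c2ccc(O)cc2)oc2cc(O)c(O)c(O)c12
F8 | step 3 | potassium 6-hydroxykaempferol 7-O-sulfate | O=c1c(O)c(-c2ccc(O)cc2)oc2cc(OS(=O)(=O)[O-])c(O)c(O)c12.[K+]
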